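Remark on the chemistry: N,2-dimethoxy-N-methylacetamide (7) is assumed to be a catalogue reagent, and 17 and 18 are drawn as single geometrical isomers although isomer mixtures would serve, because both double-bond geometries vanish when ring B aromatises.

## Structural features

The target is an achiral flavonol ether: ring A is fused to the pyranone ring C in a 4H-chromen-4-one, and C2 of ring C is bonded to C1' of a phenyl ring B. Ring A carries 5-OH, 7-OH and 8-OMe beside the ring oxygen O1, ring C carries 3-OMe, and ring B carries 2'-OH, 4'-OH and 5'-OMe. There is no stereocentre, so no neighbouring stereocentres have to be related; the only stereochemical elements in the plan are the double-bond geometries of the diene building block, and these are erased. The fragile groups are the four free phenols (the 5-OH is chelated to the C4 carbonyl, the others are electron-rich and oxidisable) and the pyranone, which is opened at C2 by hydroxide or alkoxide. The real difficulty is regiochemical. Three methyl groups must sit on O3, O8 and O5' while four similar phenolic oxygens stay free. Ring A also needs the 1,2,3,5-tetraoxygenated pattern with the ring-closing oxygen next to the methoxy group, that is the 8-methoxy and not the 6-methoxy isomer. The key step exploits ring B: the chain C2'–C3'–C4'–C5' with oxygen on C2' and C4', methoxy on C5' and hydrogen on C3' is the carbon chain of a 4-methoxyacetoacetate bis(silyl) dienol ether, so C1' and C6' can come from an ethynyl group on C2 of the chromone.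

## Logic of the disconnections

22 to 21: the two O–CH2Ph bonds on O5 and O7 are cut. The ring A phenols must be masked through base, organolithium and diene chemistry, whereas the ring B hydroxyls come out of the key step free. The gain is a neutral last step that leaves all three methyl ethers alone. The demand is that nothing else in 21 is reducible, which holds because the pyranone C2=C3 bond is tetrasubstituted and part of a vinylogous ester.

21 to 15 and 18: the bonds C1'–C2' and C5'–C6' are cut. The oxygen pattern of ring B maps onto the four carbons of 18, and C1' and C6' become an alkyne. Ring B disappears altogether, leaving a chromone with a two-carbon substituent and a diene two steps from 16. The forward step needs an alkyne whose unsubstituted carbon is the electrophilic end, a diene that reacts through its methoxy-bearing terminus first, and an adduct that aromatises by losing methanol rather than silanol.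

15 to 14: the C(sp)–Si bond is cut. A free ethynyl group with its acidic hydrogen and its acceptor character would not survive acylation and enolate chemistry, so it is carried with a silyl cap. The demand is a desilylation that is neither basic nor nucleophilic toward the product.

14 to 12 (through 13): the O1–C2 bond and the C2–C3 bond are cut. The pyranone comes from a 1,3-diketone, and the C2–C3 bond is made by intramolecular acyl transfer from oxygen to carbon, which excludes O-acylation of the enolate. This reduces the chromone to an aryl ketone and a three-carbon acid. The base must spare the silylalkyne, and ring closure must occur at the carbonyl and not at the alkyne.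

12 to 10 and 11: the ester O–C(=O) bond is cut, which places the acyl group next to the enolisable ketone. The demand is acylation of a hindered, hydrogen-bonded phenol without conjugate addition to the ynoate.

10 to 6 and 7: the aryl–carbonyl bond C4a–C4 is cut, together with the acetal on O1. The acyl group must enter between O1 and O5 and not between O5 and O7, and electrophilic acylation does not distinguish these positions reliably. A metalation directed by the acetal on O1 does, because its only free ortho position is the required carbon. The demand is regioselective lithiation in the presence of two benzyl ethers and a single addition to 7.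

6 to 3 (through 4 and 5): the C8–O bond is traced back to a C8–CHO bond, and the O–CH3 bond is cut. The oxygen that sits between two other oxygens comes from the formyl carbon by oxidative aryl migration. It is methylated at the moment when it is the only free phenol, which is what fixes the methoxy group at C8. The demand is aryl rather than hydrogen migration and no over-oxidation of the electron-rich ring.

3 to 2 to 1: three O–C bonds of protecting groups are cut. The hydroxyls of 1 are differentiated as two benzyl ethers (future O5 and O7) and one acetal (future O1). The hydrogen bond to the formyl group leaves one ortho hydroxyl for last, so the forward step must stop at dialkylation.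

18 to 17 to 16: two O–Si bonds are cut. The diene is the bis(silyl) dienol ether of a commercial β-keto ester. The demand is deprotonation at the γ-carbon and trapping on oxygen under anhydrous conditions.

## Other disconnections considered

Alternative 1: The cut runs through ring A at C4a–C5 and C8–C8a, so ring A instead of ring B is grown by the cycloaddition.
- Forward key step: 18 would add to methyl 3-bromopropiolate A2 with its methoxy-bearing terminus on the brominated carbon. Loss of methanol and desilylation would give methyl 2-bromo-4,6-dihydroxy-3-methoxybenzoate A1.
- In its favour: an ynoate is the classical, strongly activated partner for this diene class, so on intrinsic reactivity of the key step this plan is better than the chosen one. It also delivers a fully substituted ring A with the 8-methoxy/5,7-dihydroxy pattern fixed by the mechanism, which would replace the oxidation and metalation sequence of steps 2 to 4, and it uses the same diene.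
- Against it here: the ester carbon of A1 (the future C4) is flanked by bromine and an oxygen, so it is a poor electrophile for the condensation that must attach C3, C2 and ring B. O1 must be made afterwards by C–O coupling at a hindered aryl bromide next to a methoxy group. A2 is a lachrymatory, thermally labile reagent. Ring B, which the chosen plan obtains from the diene, must be prepared separately with its own oxygen pattern and protecting groups.
- Comparison: on structure it is the equal of the chosen plan for ring A and weaker for ring B and the pyranone. On mechanism it is the same reaction with a better dienophile. On step count the saving on ring A is expected to be used up by the ring B synthesis and the two extra bond constructions at C4 and O1.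

Alternative 2: Ring A is cut at C4a–C8a and C5–C6 and traced back to 4-methoxy-3-(triisopropylsilyloxy)cyclobut-2-en-1-one A4 and (triisopropylsilyloxy)acetylene A5.
- Forward key step: on heating, A4 would open to a vinylketene that adds A5 in a (2+2) sense. Four-electron opening of the new cyclobutenone, six-electron electrocyclisation and tautomerisation would give 2-methoxy-3,5-bis(triisopropylsilyloxy)phenol A3.
- In its favour: A3 is a ring A phenol in which only the future O1 is free. The differentiation that costs the chosen route steps 2 to 4 comes out of the mechanism, and on this point the alternative is better. The later acylation is also steered to the right carbon, because the other open position lies between two bulky silyl ethers.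
- Against it: neither A4 nor A5 is a catalogue compound, and each needs several steps of sensitive chemistry. The silyl ether peri to the carbonyl is unlikely to be as robust as a benzyl ether toward the strong base used to build the pyranone. The benzannulation also leaves ring B untouched, so ring B must still be attached by an acyl-transfer sequence or by the cycloaddition of step 10.
- Comparison: it is mechanistically elegant and regiochemically cleaner for ring A. It is, however, an alternative entry to an intermediate of the type of 10 rather than to the whole molecule, and from catalogue materials it is expected to be several steps longer.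

Alternative 3: No carbon–carbon bond is cut. The C8–O and C5'–O bonds are disconnected, which leads back to the complete flavonol skeleton of morin A8.
- Forward key step: 7,4'-di-O-benzyl-3-O-methylmorin A7 would be treated with K2S2O8 in aqueous alkali. The 5- and 2'-phenoxides attack peroxydisulfate through their para carbons C8 and C5'. Acid hydrolysis of the two aryl sulfates would give 7-(benzyloxy)-2-[4-(benzyloxy)-2,5-dihydroxyphenyl]-5,8-dihydroxy-3-methoxy-4H-chromen-4-one A6. Methylation of the two new hydroxyls and hydrogenolysis would finish the synthesis.
- In its favour: on step count it is clearly better than the chosen plan (about five operations from A8). All skeletal bonds are bought, and the para preference of the persulfate oxidation matches both required positions.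
- Against it: the Elbs oxidation characteristically stops at low conversion, and two such events are needed on one molecule. A6 holds two hydroquinones that are prone to air oxidation in alkali. Making A7 requires selective 3-O-methylation and 7,4'-di-O-benzylation among five hydroxyls of A8. Afterwards the 8- and 5'-hydroxyls must be methylated beside the 2'-hydroxyl, which is not deactivated by chelation as the 5-hydroxyl is, so extra protecting-group steps are likely.
- Comparison: on structure it is the equal or the better of the chosen plan, since nothing has to be built. On mechanism it rests on an electrophilic oxidation with poor throughput and uncertain chemoselectivity, whereas the chosen plan rests on carbon–carbon bond formations whose regiochemistry is set by polarisation. The chosen plan is longer, but each step can be controlled.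

Key step: step 10

## Route

Step 1
Reactants: 1 2,4,6-trihydroxybenzaldehyde
Product: 2 2,4-bis(benzyloxy)-6-hydroxybenzaldehyde
Conditions: BnBr (2.05 equiv), K2CO3, DMF, 0 °C to rt
Reagents that add atoms: benzyl bromide, BrCc1ccccc1
Why: Williamson ether synthesis; the 4-hydroxyl (para to the formyl group, most acidic) and one ortho hydroxyl are alkylated, while the last ortho hydroxyl is held in a hydrogen bond to the formyl oxygen and reacts much more slowly, so two equivalents should stop at 2.

Step 2
Reactants: 2 2,4-bis(benzyloxy)-6-hydroxybenzaldehyde
Product: 3 2,4-bis(benzyloxy)-6-(methoxymethoxy)benzaldehyde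
Conditions: MOMCl, i-Pr2NEt, CH2Cl2, 0 °C to reflux
Reagents that add atoms: chloromethyl methyl ether, COCCl
Why: O-alkylation of the chelated phenol with a reactive α-chloro ether; the acetal masks the future O1, is stable to peracid, carbonate base and butyllithium, and later directs the metalation.

Step 3
Reactants: 3 2,4-bis(benzyloxy)-6-(methoxymethoxy)benzaldehyde
Product: 6 1,5-bis(benzyloxy)-2-methoxy-3-(methoxymethoxy)benzene, via aryl formate 4 (not isolated), via phenol 5 (not isolated)
Conditions: mCPBA, NaHCO3, CH2Cl2, 0 °C to rt; aq Na2SO3 wash, evaporate; then K2CO3, MeOH–DMF, rt; MeI, rt, N2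
Reagents that add atoms: 3-chloroperoxybenzoic acid, OOC(=O)c1cccc(Cl)c1; iodomethane, CI
Why: Baeyer–Villiger (Dakin-type) oxidation in which the aryl group, made electron-rich by three ortho/para oxygens, migrates in preference to hydrogen to give formate 4; methanolysis frees phenoxide 5, the only free phenol, which is methylated in the same pot so that the methyl group lands on the future O8 and the oxidation-prone trialkoxyphenol is never handled.

Step 4
Reactants: 6 1,5-bis(benzyloxy)-2-methoxy-3-(methoxymethoxy)benzene; 7 N,2-dimethoxy-N-methylacetamide
Product: 10 1-[4,6-bis(benzyloxy)-2-hydroxy-3-methoxyphenyl]-2-methoxyethan-1-one, via aryllithium 8 (not isolated), via MOM-protected ketone 9 (not isolated)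
Conditions: n-BuLi, THF, −20 to 0 °C; 7, −78 to 0 °C; then 2 M HCl, MeOH, 45 °C
Reagents that add atoms: none
Why: Directed ortho metalation followed by Weinreb ketone synthesis; the acetal oxygens of the methoxymethoxy group are the strongest director on the ring and its only free ortho position lies between that group and a benzyloxy group, so lithiation should occur there and not between the two benzyloxy groups; the chelated tetrahedral adduct of 8 and 7 prevents double addition, and the acidic quench releases ketone 9 and cleaves its acetal, which is activated by the ortho carbonyl, while benzyl and methyl ethers stay.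

Step 5
Reactants: 10 1-[4,6-bis(benzyloxy)-2-hydroxy-3-methoxyphenyl]-2-methoxyethan-1-one; 11 3-(trimethylsilyl)prop-2-ynoic acid
Product: 12 3,5-bis(benzyloxy)-2-methoxy-6-(2-methoxyacetyl)phenyl 3-(trimethylsilyl)prop-2-ynoate
Conditions: DCC, DMAP (cat.), CH2Cl2, 0 °C to rt
Reagents that add atoms: none
Why: Steglich esterification; acyl transfer through the acylpyridinium overcomes the hindered, hydrogen-bonded phenol, and the trimethylsilyl cap shields the alkyne terminus from conjugate addition.

Step 6
Reactants: 12 3,5-bis(benzyloxy)-2-methoxy-6-(2-methoxyacetyl)phenyl 3-(trimethylsilyl)prop-2-ynoate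
Product: 14 5,7-bis(benzyloxy)-3,8-dimethoxy-2-[(trimethylsilyl)ethynyl]-4H-chromen-4-one, via diketone 13 (not isolated)
Conditions: LiN(SiMe3)2 (2.5 equiv), THF, −78 to −20 °C; AcOH; then TsOH·H2O (cat.), toluene, 50 °C
Reagents that add atoms: none
Why: Baker–Venkataraman rearrangement; the lithium enolate of the α-methoxy ketone attacks the neighbouring ester carbonyl through a six-membered transition state and the acyl group moves from oxygen to carbon to give 13; acid then closes the pyranone by addition of the phenol to the ynone carbonyl (6-exo-trig) and dehydration, a path that should outrun 6-endo-dig attack of the enol oxygen on the silyl-capped alkyne.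

Step 7
Reactants: 14 5,7-bis(benzyloxy)-3,8-dimethoxy-2-[(trimethylsilyl)ethynyl]-4H-chromen-4-one
Product: 15 5,7-bis(benzyloxy)-2-ethynyl-3,8-dimethoxy-4H-chromen-4-one
Conditions: Bu4NF, AcOH, THF, −20 to 0 °C
Reagents that add atoms: none
Why: Fluoride-induced protodesilylation of the alkynylsilane; buffering with acetic acid keeps the medium non-basic, so the electrophilic ethynylchromone is not attacked by fluoride, hydroxide or alkoxide.

Step 8
Reactants: 16 methyl 4-methoxy-3-oxobutanoate
Product: 17 methyl (2Z)-4-methoxy-3-[(trimethylsilyl)oxy]but-2-enoate
Conditions: Me3SiCl, Et3N, toluene, rt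
Reagents that add atoms: chlorotrimethylsilane, C[Si](C)(C)Cl
Why: O-silylation of the enol of the β-keto ester under soft enolisation (amine base, silyl chloride); silicon bonds to the hard oxygen terminus, and the geometry of this double bond is immaterial because it becomes a single bond in step 9.

Step 9
Reactants: 17 methyl (2Z)-4-methoxy-3-[(trimethylsilyl)oxy]but-2-enoate
Product: 18 (1Z,3Z)-1,4-dimethoxy-1,3-bis[(trimethylsilyl)oxy]buta-1,3-diene
Conditions: LiN(i-Pr)2, THF, −78 °C; Me3SiCl, −78 °C to rt; non-aqueous work-up
Reagents that add atoms: chlorotrimethylsilane, C[Si](C)(C)Cl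
Why: Deprotonation at the γ-carbon of the β-silyloxy enoate gives the extended dienolate, which is trapped on the ester oxygen; the isomer drawn has the methoxy group on the outside of the s-cis diene, and neither new double-bond geometry survives step 10.

Step 10
Reactants: 15 5,7-bis(benzyloxy)-2-ethynyl-3,8-dimethoxy-4H-chromen-4-one; 18 (1Z,3Z)-1,4-dimethoxy-1,3-bis[(trimethylsilyl)oxy]buta-1,3-diene
Product: 21 5,7-bis(benzyloxy)-2-(2,4-dihydroxy-5-methoxyphenyl)-3,8-dimethoxy-4H-chromen-4-one, via cyclohexadiene adduct 19 (not isolated), via bis(silyl ether) 20 (not isolated)
Conditions: 18 (3 equiv), toluene, 95 °C, sealed tube, argon; then 1 M HCl, THF, rt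
Reagents that add atoms: none
Why: The step is a normal-electron-demand (4+2) cycloaddition of an electron-rich 1-alkoxy-1,3-bis(silyloxy)diene with a carbonyl-conjugated alkyne followed by aromatisation, the known way from such dienes and acetylenic ketones or esters to resorcinols; here the alkyne of 15 is activated in a vinylogous way through C2=C3 by the C4 carbonyl, so heating is planned. Bond formation should be asynchronous: C4 of 18, the methoxy-bearing terminus with the largest HOMO coefficient, bonds first to the unsubstituted alkyne carbon of 15 (C5'–C6'), the site of the largest LUMO coefficient because attack there lets the charge run through C2=C3 onto the C4 oxygen, and the ketene acetal carbon C1 then closes onto the internal alkyne carbon (C1'–C2'). The six-membered carbocycle is thus closed in a suprafacial (4+2) mode; in the stepwise limit this is a Mukaiyama–Michael addition followed by six-membered ring closure of the allenyl-type enolate carbon onto the oxygen-stabilised cation. Adduct 19 has an acetal carbon at C2' and a hydrogen at C5' across the ring, so 1,4-elimination of methanol gives bis(silyl ether) 20, and dilute acid removes both silyl groups to give 21. The two sp3 carbons of 19 are lost on aromatisation, so no stereocentre has to be controlled. Regioselectivity is required and is secured by the matched polarisation of the two partners; chemoselectivity for the alkyne over the pyranone C2=C3 bond follows from C2 being fully substituted and C3 carrying a donor methoxy group; and the alkyl oxygen, more basic than the silyl oxygen, is the one expected to leave from C2', so the 2'-oxygen stays as a hydroxyl. Benzyl and methyl ethers are inert to the conditions.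

Step 11
Reactants: 21 5,7-bis(benzyloxy)-2-(2,4-dihydroxy-5-methoxyphenyl)-3,8-dimethoxy-4H-chromen-4-one
Product: 22 5,7-dihydroxy-2-(2,4-dihydroxy-5-methoxyphenyl)-3,8-dimethoxy-4H-chromen-4-one
Conditions: H2 (1 atm), Pd/C (10% zerovalent palladium on carbon), EtOAc–MeOH, rt
Reagents that add atoms: none
Why: Hydrogenolysis of the two aryl benzyl ethers over palladium metal; the tetrasubstituted, vinylogous-ester C2=C3 bond of the pyranone and the three methyl ethers are not reduced at one atmosphere and room temperature.

## Compound list

1 | 2,4,6-trihydroxybenzaldehyde | O=Cc1c(O)cc(O)cc1O | starting material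
2 | 2,4-bis(benzyloxy)-6-hydroxybenzaldehyde | O=Cc1c(O)cc(OCc2ccccc2)cc1OCc1ccccc1 | intermediate
3 | 2,4-bis(benzyloxy)-6-(methoxymethoxy)benzaldehyde | COCOc1cc(OCc2ccccc2)cc(OCc2ccccc2)c1C=O | intermediate
4 | 2,4-bis(benzyloxy)-6-(methoxymethoxy)phenyl formate | COCOc1cc(OCc2ccccc2)cc(OCc2ccccc2)c1OC=O | intermediate (not isolated)
5 | 2,4-bis(benzyloxy)-6-(methoxymethoxy)phenol | COCOc1cc(OCc2ccccc2)cc(OCc2ccccc2)c1O | intermediate (not isolated)
6 | 1,5-bis(benzyloxy)-2-methoxy-3-(methoxymethoxy)benzene | COCOc1cc(OCc2ccccc2)cc(OCc2ccccc2)c1OC | intermediate
7 | N,2-dimethoxy-N-methylacetamide | COCC(=O)N(C)OC | starting material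
8 | [4,6-bis(benzyloxy)-3-methoxy-2-(methoxymethoxy)phenyl]lithium | COCOc1c([Li])c(OCc2ccccc2)cc(OCc2ccccc2)c1OC | intermediate (not isolated)
9 | 1-[4,6-bis(benzyloxy)-3-methoxy-2-(methoxymethoxy)phenyl]-2-methoxyethan-1-one | COCOc1c(C(=O)COC)c(OCc2ccccc2)cc(OCc2ccccc2)c1OC | intermediate (not isolated)
10 | 1-[4,6-bis(benzyloxy)-2-hydroxy-3-methoxyphenyl]-2-methoxyethan-1-one | COCC(=O)c1c(O)c(OC)c(OCc2ccccc2)cc1OCc1ccccc1 | intermediate
11 | 3-(trimethylsilyl)prop-2-ynoic acid | C[Si](C)(C)C#CC(=O)O | starting material
12 | 3,5-bis(benzyloxy)-2-methoxy-6-(2-methoxyacetyl)phenyl 3-(trimethylsilyl)prop-2-ynoate | COCC(=O)c1c(OC(=O)C#C[Si](C)(C)C)c(OC)c(OCc2ccccc2)cc1OCc1ccccc1 | intermediate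
13 | 1-[4,6-bis(benzyloxy)-2-hydroxy-3-methoxyphenyl]-2-methoxy-5-(trimethylsilyl)pent-4-yne-1,3-dione (enolisable, C2 not defined) | COC(C(=O)C#C[Si](C)(C)C)C(=O)c1c(O)c(OC)c(OCc2ccccc2)cc1OCc1ccccc1 | intermediate (not isolated)
14 | 5,7-bis(benzyloxy)-3,8-dimethoxy-2-[(trimethylsilyl)ethynyl]-4H-chromen-4-one | COc1c(C#C[Si](C)(C)C)oc2c(OC)c(OCc3ccccc3)cc(OCc3ccccc3)c2c1=O | intermediate
15 | 5,7-bis(benzyloxy)-2-ethynyl-3,8-dimethoxy-4H-chromen-4-one | C#Cc1oc2c(OC)c(OCc3ccccc3)cc(OCc3ccccc3)c2c(=O)c1OC | intermediate
16 | methyl 4-methoxy-3-oxobutanoate (methyl 4-methoxyacetoacetate) | COCC(=O)CC(=O)OC | starting material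
17 | methyl (2Z)-4-methoxy-3-[(trimethylsilyl)oxy]but-2-enoate | COC/C(O[Si](C)(C)C)=C/C(=O)OC | intermediate
18 | (1Z,3Z)-1,4-dimethoxy-1,3-bis[(trimethylsilyl)oxy]buta-1,3-diene | CO/C=C(O[Si](C)(C)C)/C=C(/OC)O[Si](C)(C)C | intermediate
19 | 5,7-bis(benzyloxy)-2-{3,6-dimethoxy-4,6-bis[(trimethylsilyl)oxy]cyclohexa-1,4-dien-1-yl}-3,8-dimethoxy-4H-chromen-4-one (mixture of diastereomers) | COC1C=C(c2oc3c(OC)c(OCc4ccccc4)cc(OCc4ccccc4)c3c(=O)c2OC)C(OC)(O[Si](C)(C)C)C=C1O[Si](C)(C)C | intermediate (not isolated)
20 | 5,7-bis(benzyloxy)-3,8-dimethoxy-2-{5-methoxy-2,4-bis[(trimethylsilyl)oxy]phenyl}-4H-chromen-4-one | COc1cc(-c2oc3c(OC)c(OCc4ccccc4)cc(OCc4ccccc4)c3c(=O)c2OC)c(O[Si](C)(C)C)cc1O[Si](C)(C)C | intermediate (not isolated)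
21 | 5,7-bis(benzyloxy)-2-(2,4-dihydroxy-5-methoxyphenyl)-3,8-dimethoxy-4H-chromen-4-one | COc1cc(-c2oc3c(OC)c(OCc4ccccc4)cc(OCc4ccccc4)c3c(=O)c2OC)c(O)cc1O | intermediate
22 | 5,7-dihydroxy-2-(2,4-dihydroxy-5-methoxyphenyl)-3,8-dimethoxy-4H-chromen-4-one (5,7,2',4'-tetrahydroxy-3,8,5'-trimethoxyflavone) | COc1cc(-c2oc3c(OC)c(O)cc(O)c3c(=O)c2OC)c(O)cc1O | target

## Step count and least certain steps

Total step count: 11. Longest linear sequence: 9 steps (steps 1 to 7, 10 and 11, from 1 to 22); the diene branch (steps 8 and 9) joins at step 10.

**Key step (step 10).** The most likely failure is a slow cycloaddition, because the alkyne is activated only through the pyranone double bond. Thermal or hydrolytic decay of the diene, addition of the diene to the pyranone, or arrest after the first carbon–carbon bond could then take over. A smaller risk is ionisation at C2' with loss of silanol in place of methanol, which would leave a methyl ether on the 2'-oxygen. The fallback sets out from 18 and 10 and comes back at 22, and it keeps the diene but gives it its classical partner. 18 is heated with methyl propiolate, which by the same regiochemical logic should give methyl 2,4-dihydroxy-5-methoxybenzoate F1 after loss of methanol and desilylation. Double benzylation (BnBr, K2CO3) gives methyl 2,4-bis(benzyloxy)-5-methoxybenzoate F2, and saponification gives 2,4-bis(benzyloxy)-5-methoxybenzoic acid F3. F3 is esterified with 10 as in step 5 to 3,5-bis(benzyloxy)-2-methoxy-6-(2-methoxyacetyl)phenyl 2,4-bis(benzyloxy)-5-methoxybenzoate F4. Baker–Venkataraman rearrangement as in step 6 gives 1-[4,6-bis(benzyloxy)-2-hydroxy-3-methoxyphenyl]-3-[2,4-bis(benzyloxy)-5-methoxyphenyl]-2-methoxypropane-1,3-dione F5, and acid cyclodehydration gives 5,7-bis(benzyloxy)-2-[2,4-bis(benzyloxy)-5-methoxyphenyl]-3,8-dimethoxy-4H-chromen-4-one F6. Hydrogenolysis under the conditions of step 11 removes all four benzyl groups and gives 22.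

**Step 4.** Lithiation could occur at the position between the two benzyloxy groups or at a benzylic methylene (followed by Wittig rearrangement), and the aryllithium could deprotonate 7 instead of adding to it. The fallback sets out from 6 and comes back at 10, replacing metalation by electrophilic substitution under chelation control. Acid cleavage of the acetal (HCl, MeOH) gives 3,5-bis(benzyloxy)-2-methoxyphenol F7. F7 is acylated with methoxyacetic acid and BF3·OEt2; the difluoroboron chelate of the ortho-hydroxy ketone is the thermodynamic sink and only one ortho position is free, so 10 should result.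

**Step 6.** The diketone enol oxygen could close on the alkyne (6-endo-dig) to give a γ-pyrone, or the base could remove silicon or add to the ynone. The fallback sets out from 10 and comes back at 15, introducing the alkyne after the chromone is complete. Kostanecki–Robinson acylation (Ac2O, NaOAc, heat) gives 5,7-bis(benzyloxy)-3,8-dimethoxy-2-methyl-4H-chromen-4-one F8. SeO2 oxidation of the vinylogously activated methyl group gives 5,7-bis(benzyloxy)-3,8-dimethoxy-4-oxo-4H-chromene-2-carbaldehyde F9. Ohira–Bestmann homologation (dimethyl (1-diazo-2-oxopropyl)phosphonate, K2CO3, MeOH, 0 °C) then gives 15.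

**Step 1.** Over-alkylation to the tribenzyl ether and C-benzylation of the phloroglucinol ring would erode the selectivity on which the later differentiation rests. The fallback sets out from 1 and comes back at 2. Exhaustive benzylation (BnBr in excess, K2CO3, DMF) gives 2,4,6-tris(benzyloxy)benzaldehyde F10. Chelation-controlled removal of one benzyl group ortho to the formyl group with MgBr2·OEt2 then gives 2.

## Further compounds

F1 | step 10 | methyl 2,4-dihydroxy-5-methoxybenzoate | COC(=O)c1cc(OC)c(O)cc1O
F2 | step 10 | methyl 2,4-bis(benzyloxy)-5-methoxybenzoate | COC(=O)c1cc(OC)c(OCc2ccccc2)cc1OCc1ccccc1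
F3 | step 10 | 2,4-bis(benzyloxy)-5-methoxybenzoic acid | OC(=O)c1cc(OC)c(OCc2ccccc2)cc1OCc1ccccc1
F4 | step 10 | 3,5-bis(benzyloxy)-2-methoxy-6-(2-methoxyacetyl)phenyl 2,4-bis(benzyloxy)-5-methoxybenzoate | COCC(=O)c1c(OC(=O)c2cc(OC)c(OCc3ccccc3)cc2OCc2ccccc2)c(OC)c(OCc2ccccc2)cc1OCc1ccccc1
F5 | step 10 | 1-[4,6-bis(benzyloxy)-2-hydroxy-3-methoxyphenyl]-3-[2,4-bis(benzyloxy)-5-methoxyphenyl]-2-methoxypropane-1,3-dione | COC(C(=O)c1cc(OC)c(OCc2ccccc2)cc1OCc1ccccc1)C(=O)c1c(O)c(OC)c(OCc2ccccc2)cc1OCc1ccccc1
F6 | step 10 | 5,7-bis(benzyloxy)-2-[2,4-bis(benzyloxy)-5-methoxyphenyl]-3,8-dimethoxy-4H-chromen-4-one | COc1cc(-c2oc3c(OC)c(OCc4ccccc4)cc(OCc4ccccc4)c3c(=O)c2OC)c(OCc2ccccc2)cc1OCc1ccccc1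
F7 | step 4 | 3,5-bis(benzyloxy)-2-methoxyphenol | COc1c(O)cc(OCc2ccccc2)cc1OCc1ccccc1
F8 | step 6 | 5,7-bis(benzyloxy)-3,8-dimethoxy-2-methyl-4H-chromen-4-one | COc1c(C)oc2c(OC)c(OCc3ccccc3)cc(OCc3ccccc3)c2c1=O
F9 | step 6 | 5,7-bis(benzyloxy)-3,8-dimethoxy-4-oxo-4H-chromene-2-carbaldehyde | COc1c(C=O)oc2c(OC)c(OCc3ccccc3)cc(OCc3ccccc3)c2c1=O
F10 | step 1 | 2,4,6-tris(benzyloxy)benzaldehyde | O=Cc1c(OCc2ccccc2)cc(OCc2ccccc2)cc1OCc1ccccc1
A1 | alternative 1 | methyl 2-bromo-4,6-dihydroxy-3-methoxybenzoate | COC(=O)c1c(O)cc(O)c(OC)c1Br
A2 | alternative 1 | methyl 3-bromopropiolate | COC(=O)C#CBr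
A3 | alternative 2 | 2-methoxy-3,5-bis(triisopropylsilyloxy)phenol | COc1c(O)cc(O[Si](C(C)C)(C(C)C)C(C)C)cc1O[Si](C(C)C)(C(C)C)C(C)C
A4 | alternative 2 | 4-methoxy-3-(triisopropylsilyloxy)cyclobut-2-en-1-one (racemic) | COC1C(=O)C=C1O[Si](C(C)C)(C(C)C)C(C)C
A5 | alternative 2 | (triisopropylsilyloxy)acetylene | C#CO[Si](C(C)C)(C(C)C)C(C)C
A6 | alternative 3 | 7-(benzyloxy)-2-[4-(benzyloxy)-2,5-dihydroxyphenyl]-5,8-dihydroxy-3-methoxy-4H-chromen-4-one | COc1c(-c2cc(O)c(OCc3ccccc3)cc2O)oc2c(O)c(OCc3ccccc3)cc(O)c2c1=O
A7 | alternative 3 | 7-(benzyloxy)-2-[4-(benzyloxy)-2-hydroxyphenyl]-5-hydroxy-3-methoxy-4H-chromen-4-one (7,4'-di-O-benzyl-3-O-methylmorin) | COc1c(-c2ccc(OCc3ccccc3)cc2O)oc2cc(OCc3ccccc3)cc(O)c2c1=O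
A8 | alternative 3 | morin (3,5,7,2',4'-pentahydroxyflavone) | O=c1c(O)c(-c2ccc(O)cc2O)oc2cc(O)cc(O)c12
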